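**Retrosynthetic overview**
1. The last C–C bond is the one between catechol carbon C4' and the benzylic CH2. It is made by anti-Markovnikov radical hydroarylation of vinyl ester 15 with the aryl radical from iodide 19; only desilylation follows.
2. Enabling feature: the ester oxygen sits two atoms from the arene (acyl–O–CH2–CH2–C4' of the benzene ring). The bridge is therefore an O-vinyl (enol) ester at the alkene oxidation level, whose oxygen sends a σ-aryl radical to the terminal CH2 and stabilises the adduct radical for hydrogen-atom transfer.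
3. The 3,4-dihydro-2H-pyran (O1, C2–C6) is the second ring formed. It arises by acid-catalysed transposition of δ-lactone 10, in which the lactone carbonyl becomes the C5 ester and the orthoformate carbon becomes C6.
4. The δ-lactone (first ring) comes from acrylate ring-closing metathesis. C4 is set by Mukaiyama–Michael addition anti to the C3 substituent, and C2/C3 by Ir-catalysed anti-(hydroxymethyl)allylation of ethanol with racemic vinyl ethylene carbonate, which is stereoconvergent.
5. Ring order: δ-lactone, then dihydropyran; the benzene ring is bought as 4-bromocatechol.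

Key step: step 11

Remark: locants C2–C6 follow the pyran numbering of the target (O1, C2 methyl, C3 CH2O, C4 acetic arm, C5 ester, C6). The bisphosphine antipode in step 1 is to be chosen by the established stereochemical model so that the (2R,3R)-diol results.

**Route**

Step 1
Reactants: 1 ethanol; 2 rac-4-ethenyl-1,3-dioxolan-2-one
Product: 4 (2R,3R)-2-ethenylbutane-1,3-diol, via acetaldehyde 3 (not isolated)
Conditions: [Ir(cod)Cl]2 (2.5 mol%), SEGPHOS (5 mol%, one antipode), 4-cyano-3-nitrobenzoic acid (10 mol%), K3PO4 (cat.), THF, 90 °C, sealed tube, EtOH in excess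
Reagents that add atoms: none
Why: Ir-catalysed transfer-hydrogenative carbonyl (hydroxymethyl)allylation, in which ethanol is dehydrogenated to 3, ionisation and decarboxylation of racemic 2 give an (E)-σ-allyl iridium that adds through a closed chair transition state (anti relationship of C2/C3), the chiral bisphosphine sets the absolute configuration, and both enantiomers of 2 converge because its stereocentre is lost on ionisation.

Step 2
Reactants: 4 (2R,3R)-2-ethenylbutane-1,3-diol
Product: 5 (2R,3R)-3-{[tert-butyl(diphenyl)silyl]oxymethyl}pent-4-en-2-ol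
Conditions: TBDPSCl (1.05 equiv), imidazole, CH2Cl2, 0 °C
Reagents that add atoms: tert-butyl(chloro)diphenylsilane, CC(C)(C)[Si](Cl)(c1ccccc1)c1ccccc1
Why: Chemoselective silylation of the primary hydroxyl by a bulky silyl chloride, the acid-resistant silyl group being chosen to survive the acidic ring transposition of step 6.

Step 3
Reactants: 5 (2R,3R)-3-{[tert-butyl(diphenyl)silyl]oxymethyl}pent-4-en-2-ol
Product: 6 (2R,3R)-3-{[tert-butyl(diphenyl)silyl]oxymethyl}pent-4-en-2-yl prop-2-enoate
Conditions: acryloyl chloride, Et3N, DMAP (cat.), CH2Cl2, 0 °C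
Reagents that add atoms: acryloyl chloride, C=CC(=O)Cl
Why: DMAP-catalysed O-acylation of the secondary alcohol with an acyl chloride, which touches no stereocentre.

Step 4
Reactants: 6 (2R,3R)-3-{[tert-butyl(diphenyl)silyl]oxymethyl}pent-4-en-2-yl prop-2-enoate
Product: 7 (5R,6R)-5-{[tert-butyl(diphenyl)silyl]oxymethyl}-6-methyl-5,6-dihydro-2H-pyran-2-one
Conditions: (H2IMes)(PCy3)Cl2Ru=CHPh (5 mol%), CH2Cl2 (0.01 M), 40 °C
Reagents that add atoms: none
Why: Ring-closing olefin metathesis of the acrylate with the terminal vinyl group closes the six-membered unsaturated δ-lactone with loss of ethene and leaves both stereocentres untouched.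

Step 5
Reactants: 7 (5R,6R)-5-{[tert-butyl(diphenyl)silyl]oxymethyl}-6-methyl-5,6-dihydro-2H-pyran-2-one; 8 tert-butyl[(1-methoxyethenyl)oxy]dimethylsilane
Product: 10 methyl 2-[(4S,5R,6R)-5-{[tert-butyl(diphenyl)silyl]oxymethyl}-3-(dimethoxymethyl)-6-methyl-2-oxooxan-4-yl]acetate (C3 epimers), via lactone silyl ketene acetal 9 (not isolated)
Conditions: 8 (1.1 equiv), HNTf2 (3 mol%), CH2Cl2, −78 °C; then HC(OMe)3 (2 equiv), TMSOTf (10 mol%), −78 → −40 °C
Reagents that add atoms: trimethyl orthoformate, COC(OC)OC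
Why: Silyl-Lewis-acid-catalysed Mukaiyama–Michael addition should occur axially at C4 anti to the neighbouring CH2OSi group (1,2-induction, sets 4S), and the regiodefined silyl ketene acetal 9 is then alkylated by the dialkoxycarbenium ion of the orthoformate (Mukaiyama-type acetal alkylation), which places the future C6 carbon only on the lactone α-carbon, the new α-stereocentre being inconsequential.

Step 6
Reactants: 10 methyl 2-[(4S,5R,6R)-5-{[tert-butyl(diphenyl)silyl]oxymethyl}-3-(dimethoxymethyl)-6-methyl-2-oxooxan-4-yl]acetate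
Product: 12 methyl (2R,3R,4S)-3-{[tert-butyl(diphenyl)silyl]oxymethyl}-4-(2-methoxy-2-oxoethyl)-2-methyl-3,4-dihydro-2H-pyran-5-carboxylate, via cyclic methyl acetal 11 (not isolated)
Conditions: CSA (0.2 equiv), MeOH, 45 °C; then PPTS (cat.), PhMe, 90 °C
Reagents that add atoms: methanol, CO
Why: Acid-catalysed α-acyl-lactone rearrangement, in which methanolysis of the lactone frees the C2 hydroxyl, this closes 6-exo onto the acetal carbon to give 11, and loss of methanol into conjugation with the ester gives the β-alkoxyacrylate, with C2, C3 and C4 untouched because only acyl–O and acetal C–O bonds are broken.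

Step 7
Reactants: 12 methyl (2R,3R,4S)-3-{[tert-butyl(diphenyl)silyl]oxymethyl}-4-(2-methoxy-2-oxoethyl)-2-methyl-3,4-dihydro-2H-pyran-5-carboxylate
Product: 14 2-[(2R,3R,4S)-3-{[tert-butyl(diphenyl)silyl]oxymethyl}-5-(methoxycarbonyl)-2-methyl-3,4-dihydro-2H-pyran-4-yl]acetic acid, via lithium carboxylate 13 (not isolated)
Conditions: LiOH·H2O (1.2 equiv), THF/H2O 3:1, 0 °C; then 1 M HCl to pH 3, 0 °C
Reagents that add atoms: lithium hydroxide, [Li+].[OH-]
Why: Chemoselective saponification, since the saturated acetate ester is hydrolysed far faster than the C5 ester, a vinylogous carbonate deactivated by donation from the ring oxygen.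

Step 8
Reactants: 14 2-[(2R,3R,4S)-3-{[tert-butyl(diphenyl)silyl]oxymethyl}-5-(methoxycarbonyl)-2-methyl-3,4-dihydro-2H-pyran-4-yl]acetic acid
Product: 15 methyl (2R,3R,4S)-3-{[tert-butyl(diphenyl)silyl]oxymethyl}-4-[2-(ethenyloxy)-2-oxoethyl]-2-methyl-3,4-dihydro-2H-pyran-5-carboxylate
Conditions: Pd(OAc)2 (5 mol%), KOH (10 mol%), vinyl acetate (solvent), 25–40 °C, dark
Reagents that add atoms: vinyl acetate, CC(=O)OC=C
Why: Pd(II)-catalysed transvinylation (vinyl interchange by acyloxypalladation and β-acetate elimination), driven by the large excess of vinyl acetate.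

Step 9
Reactants: 16 4-bromobenzene-1,2-diol
Product: 17 4-bromo-1,2-bis[(tert-butyldimethylsilyl)oxy]benzene
Conditions: TBSCl (2.4 equiv), imidazole (5 equiv), DMF, 25 °C
Reagents that add atoms: tert-butyl(chloro)dimethylsilane, CC(C)(C)[Si](C)(C)Cl
Why: Standard silyl ether formation masks both phenols of the oxidation-prone, hydrogen-donating catechol for the radical step.

Step 10
Reactants: 17 4-bromo-1,2-bis[(tert-butyldimethylsilyl)oxy]benzene
Product: 19 1,2-bis[(tert-butyldimethylsilyl)oxy]-4-iodobenzene, via aryllithium 18 (not isolated)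
Conditions: n-BuLi (1.05 equiv), THF, −78 °C; then I2 (1.1 equiv), −78 → 0 °C
Reagents that add atoms: n-butyllithium, [Li]CCCC (lithium of 18 only); iodine, II
Why: Bromine–lithium exchange followed by iodinolysis gives the more easily reduced aryl iodide, the exchange at −78 °C being faster than any silyl migration.

Step 11
Reactants: 15 methyl (2R,3R,4S)-3-{[tert-butyl(diphenyl)silyl]oxymethyl}-4-[2-(ethenyloxy)-2-oxoethyl]-2-methyl-3,4-dihydro-2H-pyran-5-carboxylate; 19 1,2-bis[(tert-butyldimethylsilyl)oxy]-4-iodobenzene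
Product: 20 methyl (2R,3R,4S)-4-[2-(2-{3,4-bis[(tert-butyldimethylsilyl)oxy]phenyl}ethoxy)-2-oxoethyl]-3-{[tert-butyl(diphenyl)silyl]oxymethyl}-2-methyl-3,4-dihydro-2H-pyran-5-carboxylate
Conditions: 19 (3 equiv), N-phenylphenothiazine (5 mol%), cyclohexanethiol (10 mol%), HCO2Na (3 equiv), degassed DMSO, 390–450 nm LEDs, 25 °C
Reagents that add atoms: none
Why: Photoexcited N-phenylphenothiazine transfers an electron to iodide 19, loss of iodide gives the σ-aryl radical at C4' of the protected catechol, this adds to the terminal CH2 of the O-vinyl group of 15, and the resulting α-acyloxyalkyl radical takes a hydrogen atom from the thiol, whose thiyl radical is returned to thiol by formate while the CO2 radical anion closes the photocatalytic cycle. The closest known reaction type is the photoredox/hydrogen-atom-transfer anti-Markovnikov hydroarylation of heteroatom-substituted alkenes (N-vinyl carbamates and related O- and N-vinyl compounds) with aryl halides, together with the classical addition of aryl radicals to vinyl acetate. No ring is closed and no stereocentre is created; C2, C3 and C4 are remote from the radical site and the medium is neutral, so they should be carried through unchanged. The step needs regioselectivity for the CH2 terminus, which the enol-ester oxygen secures because attack there gives the oxygen-stabilised secondary radical at an unhindered carbon, the opposite of the Markovnikov sense that metal-hydride or cationic hydroarylation would give. It also needs chemoselectivity for the vinyl ester over the ring C5=C6 bond, which is secured by the substitution of that alkene (internal, trisubstituted, donor-substituted at C6 and flanked by the ring) and by using 19 in excess so that aryl radicals lost to solvent end as the inert arene.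

Step 12
Reactants: 20 methyl (2R,3R,4S)-4-[2-(2-{3,4-bis[(tert-butyldimethylsilyl)oxy]phenyl}ethoxy)-2-oxoethyl]-3-{[tert-butyl(diphenyl)silyl]oxymethyl}-2-methyl-3,4-dihydro-2H-pyran-5-carboxylate
Product: 21 methyl (2R,3R,4S)-4-{2-[2-(3,4-dihydroxyphenyl)ethoxy]-2-oxoethyl}-3-(hydroxymethyl)-2-methyl-3,4-dihydro-2H-pyran-5-carboxylate
Conditions: HF·pyridine (excess), pyridine, THF, 0 → 25 °C, plastic vessel, argon
Reagents that add atoms: none
Why: Fluoride-mediated Si–O cleavage under buffered, weakly acidic conditions should remove the two aryl and the one alkyl silyl ether without touching the esters, the enol ether or the catechol, and avoids base that would promote lactonisation of the freed primary alcohol.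

**Compound list**
1 | ethanol | CCO | starting material
2 | rac-4-ethenyl-1,3-dioxolan-2-one (vinyl ethylene carbonate) | C=CC1COC(=O)O1 | starting material
3 | acetaldehyde | CC=O | intermediate
4 | (2R,3R)-2-ethenylbutane-1,3-diol | O[C@H](C)[C@@H](CO)C=C | intermediate
5 | (2R,3R)-3-{[tert-butyl(diphenyl)silyl]oxymethyl}pent-4-en-2-ol | O[C@H](C)[C@@H](CO[Si](c1ccccc1)(c1ccccc1)C(C)(C)C)C=C | intermediate
6 | (2R,3R)-3-{[tert-butyl(diphenyl)silyl]oxymethyl}pent-4-en-2-yl prop-2-enoate | C=CC(=O)O[C@H](C)[C@@H](CO[Si](c1ccccc1)(c1ccccc1)C(C)(C)C)C=C | intermediate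
7 | (5R,6R)-5-{[tert-butyl(diphenyl)silyl]oxymethyl}-6-methyl-5,6-dihydro-2H-pyran-2-one | O=C1O[C@H](C)[C@@H](CO[Si](c2ccccc2)(c2ccccc2)C(C)(C)C)C=C1 | intermediate
8 | tert-butyl[(1-methoxyethenyl)oxy]dimethylsilane (silyl ketene acetal of methyl acetate) | C=C(OC)O[Si](C)(C)C(C)(C)C | starting material
9 | methyl 2-[(2R,3R,4S)-6-[(tert-butyldimethylsilyl)oxy]-3-{[tert-butyl(diphenyl)silyl]oxymethyl}-2-methyl-3,4-dihydro-2H-pyran-4-yl]acetate | C1=C(O[Si](C)(C)C(C)(C)C)O[C@H](C)[C@@H](CO[Si](c2ccccc2)(c2ccccc2)C(C)(C)C)[C@@H]1CC(=O)OC | intermediate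
10 | methyl 2-[(4S,5R,6R)-5-{[tert-butyl(diphenyl)silyl]oxymethyl}-3-(dimethoxymethyl)-6-methyl-2-oxooxan-4-yl]acetate (C3 epimers) | COC(OC)C1C(=O)O[C@H](C)[C@@H](CO[Si](c2ccccc2)(c2ccccc2)C(C)(C)C)[C@@H]1CC(=O)OC | intermediate
11 | methyl (2R,3R,4S)-3-{[tert-butyl(diphenyl)silyl]oxymethyl}-6-methoxy-4-(2-methoxy-2-oxoethyl)-2-methyloxane-5-carboxylate (epimers at C5 and C6) | COC(=O)C1C(OC)O[C@H](C)[C@@H](CO[Si](c2ccccc2)(c2ccccc2)C(C)(C)C)[C@@H]1CC(=O)OC | intermediate
12 | methyl (2R,3R,4S)-3-{[tert-butyl(diphenyl)silyl]oxymethyl}-4-(2-methoxy-2-oxoethyl)-2-methyl-3,4-dihydro-2H-pyran-5-carboxylate | COC(=O)C1=CO[C@H](C)[C@@H](CO[Si](c2ccccc2)(c2ccccc2)C(C)(C)C)[C@@H]1CC(=O)OC | intermediate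
13 | lithium 2-[(2R,3R,4S)-3-{[tert-butyl(diphenyl)silyl]oxymethyl}-5-(methoxycarbonyl)-2-methyl-3,4-dihydro-2H-pyran-4-yl]acetate | COC(=O)C1=CO[C@H](C)[C@@H](CO[Si](c2ccccc2)(c2ccccc2)C(C)(C)C)[C@@H]1CC(=O)[O-].[Li+] | intermediate
14 | 2-[(2R,3R,4S)-3-{[tert-butyl(diphenyl)silyl]oxymethyl}-5-(methoxycarbonyl)-2-methyl-3,4-dihydro-2H-pyran-4-yl]acetic acid | COC(=O)C1=CO[C@H](C)[C@@H](CO[Si](c2ccccc2)(c2ccccc2)C(C)(C)C)[C@@H]1CC(=O)O | intermediate
15 | methyl (2R,3R,4S)-3-{[tert-butyl(diphenyl)silyl]oxymethyl}-4-[2-(ethenyloxy)-2-oxoethyl]-2-methyl-3,4-dihydro-2H-pyran-5-carboxylate (vinyl ester) | COC(=O)C1=CO[C@H](C)[C@@H](CO[Si](c2ccccc2)(c2ccccc2)C(C)(C)C)[C@@H]1CC(=O)OC=C | intermediate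
16 | 4-bromobenzene-1,2-diol | Oc1ccc(Br)cc1O | starting material
17 | 4-bromo-1,2-bis[(tert-butyldimethylsilyl)oxy]benzene | Brc1ccc(O[Si](C)(C)C(C)(C)C)c(O[Si](C)(C)C(C)(C)C)c1 | intermediate
18 | {3,4-bis[(tert-butyldimethylsilyl)oxy]phenyl}lithium | [Li]c1ccc(O[Si](C)(C)C(C)(C)C)c(O[Si](C)(C)C(C)(C)C)c1 | intermediate
19 | 1,2-bis[(tert-butyldimethylsilyl)oxy]-4-iodobenzene | Ic1ccc(O[Si](C)(C)C(C)(C)C)c(O[Si](C)(C)C(C)(C)C)c1 | intermediate
20 | methyl (2R,3R,4S)-4-[2-(2-{3,4-bis[(tert-butyldimethylsilyl)oxy]phenyl}ethoxy)-2-oxoethyl]-3-{[tert-butyl(diphenyl)silyl]oxymethyl}-2-methyl-3,4-dihydro-2H-pyran-5-carboxylate | COC(=O)C1=CO[C@H](C)[C@@H](CO[Si](c2ccccc2)(c2ccccc2)C(C)(C)C)[C@@H]1CC(=O)OCCc1ccc(O[Si](C)(C)C(C)(C)C)c(O[Si](C)(C)C(C)(C)C)c1 | intermediate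
21 | methyl (2R,3R,4S)-4-{2-[2-(3,4-dihydroxyphenyl)ethoxy]-2-oxoethyl}-3-(hydroxymethyl)-2-methyl-3,4-dihydro-2H-pyran-5-carboxylate | COC(=O)C1=CO[C@H](C)[C@@H](CO)[C@@H]1CC(=O)OCCc1ccc(O)c(O)c1 | target

**Step count and risks**
Total steps: 12. Longest linear sequence: 10 (steps 1–8, 11, 12).

Most likely to fail, step 11: the aryl radical may add to C6 of the ring enol ether–acrylate or be lost to hydrogen abstraction from the solvent before it meets the vinyl ester. The thiol co-catalyst may also be consumed by thiol–ene addition, and formate may slowly strip the aryl silyl groups. Reversible hydrogen abstraction at the allylic C4–H could erode its configuration. The fallback sets out from acid 14 and avoids a free aryl radical altogether. Esterification of 14 with 2-bromoethanol (EDC·HCl, DMAP, CH2Cl2) should give the 2-bromoethyl ester F1. A nickel/photoredox silyl-radical-mediated cross-electrophile coupling of F1 with aryl bromide 17 (Ir photocatalyst, NiCl2·glyme, dtbbpy, (TMS)3SiH, Na2CO3, DME, blue LEDs) would then form the same aryl–CH2 bond through bromine abstraction from F1 and capture of the primary alkyl radical at nickel. This fallback comes back to the route at 20.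

Second, step 5: facial selectivity at C4 may be insufficient, 1,2-addition may compete, or the silyl ketene acetal may be protonated before the orthoformate traps it. The fallback sets out from lactone 7 and uses thermodynamic enolate chemistry. DBU-mediated Michael addition of dimethyl malonate should give the trans adduct dimethyl 2-[(2R,3R,4R)-3-{[tert-butyl(diphenyl)silyl]oxymethyl}-2-methyl-6-oxooxan-4-yl]propanedioate F2. With the malonate masked as its own enolate, NaH (2.2 equiv) and methyl formate would formylate only the lactone α-carbon to give the hydroxymethylene lactone F3. HCl/MeOH followed by TsOH in toluene would transpose the ring to the malonyl dihydropyran F4, and Krapcho dealkoxycarbonylation (LiCl, wet DMSO, 140 °C) would return to the route at 12.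

Third, step 8: the palladium catalyst may decompose to metal before the vinyl interchange reaches useful conversion, and the equilibrium may reverse during concentration. The fallback sets out from acid 14 and makes the enol ester by elimination instead. Esterification with 2-(phenylselanyl)ethanol (EDC·HCl, DMAP) should give the selenide ester F5. Oxidation with NaIO4 (NaHCO3, MeOH/H2O) would give the selenoxide F6, whose thermal syn-elimination (iPr2NH, PhMe, 90 °C) can only proceed toward the O–CH2 carbon. This comes back to the route at 15.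

**Further compounds**
F1 | step 11 | methyl (2R,3R,4S)-4-[2-(2-bromoethoxy)-2-oxoethyl]-3-{[tert-butyl(diphenyl)silyl]oxymethyl}-2-methyl-3,4-dihydro-2H-pyran-5-carboxylate | COC(=O)C1=CO[C@H](C)[C@@H](CO[Si](c2ccccc2)(c2ccccc2)C(C)(C)C)[C@@H]1CC(=O)OCCBr
F2 | step 5 | dimethyl 2-[(2R,3R,4R)-3-{[tert-butyl(diphenyl)silyl]oxymethyl}-2-methyl-6-oxooxan-4-yl]propanedioate | C1C(=O)O[C@H](C)[C@@H](CO[Si](c2ccccc2)(c2ccccc2)C(C)(C)C)[C@@H]1C(C(=O)OC)C(=O)OC
F3 | step 5 | dimethyl 2-[(2R,3R,4R)-3-{[tert-butyl(diphenyl)silyl]oxymethyl}-5-(hydroxymethylidene)-2-methyl-6-oxooxan-4-yl]propanedioate | OC=C1C(=O)O[C@H](C)[C@@H](CO[Si](c2ccccc2)(c2ccccc2)C(C)(C)C)[C@@H]1C(C(=O)OC)C(=O)OC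
F4 | step 5 | dimethyl 2-[(2R,3R,4R)-3-{[tert-butyl(diphenyl)silyl]oxymethyl}-5-(methoxycarbonyl)-2-methyl-3,4-dihydro-2H-pyran-4-yl]propanedioate | COC(=O)C1=CO[C@H](C)[C@@H](CO[Si](c2ccccc2)(c2ccccc2)C(C)(C)C)[C@@H]1C(C(=O)OC)C(=O)OC
F5 | step 8 | methyl (2R,3R,4S)-3-{[tert-butyl(diphenyl)silyl]oxymethyl}-2-methyl-4-{2-oxo-2-[2-(phenylselanyl)ethoxy]ethyl}-3,4-dihydro-2H-pyran-5-carboxylate | COC(=O)C1=CO[C@H](C)[C@@H](CO[Si](c2ccccc2)(c2ccccc2)C(C)(C)C)[C@@H]1CC(=O)OCC[Se]c1ccccc1
F6 | step 8 | methyl (2R,3R,4S)-3-{[tert-butyl(diphenyl)silyl]oxymethyl}-2-methyl-4-{2-oxo-2-[2-(phenylseleninyl)ethoxy]ethyl}-3,4-dihydro-2H-pyran-5-carboxylate | COC(=O)C1=CO[C@H](C)[C@@H](CO[Si](c2ccccc2)(c2ccccc2)C(C)(C)C)[C@@H]1CC(=O)OCC[Se](=O)c1ccccc1
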